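How much substrate stands in the flask at 5.0 h, and how much has gone on to mono adduct and beyond?

| setting | eta | alpha | beta | flask |
|---|---|---|---|---|
| substrate | 0.053 M | 0.053 M | 0.11 M | 0.053 M |
| reagent | 0.071 M | 0.16 M | 0.106 M | 0.106 M |
| remark | run made earlier | run made earlier | run made earlier |  |
| time |  |  |  | 5.0 h |

| run | time / h | substrate / % | mono adduct / % |
|---|---|---|---|
| eta | 0.333 | 83.4 | 16.8 |
| eta | 0.667 | 70.9 | 26.6 |
| eta | 1.50 | 51.8 | 44.8 |
| eta | 4.00 | 26.0 | 66.7 |
| alpha | 1.00 | 32.5 | 58.8 |
| alpha | 2.00 | 13.0 | 72.9 |
| alpha | 3.00 | 6.0 | 77.0 |
| alpha | 4.00 | 3.7 | 76.6 |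
| beta | 0.500 | 70.9 | 29.1 |
| beta | 1.33 | 47.5 | 48.8 |
| beta | 2.50 | 34.1 | 61.6 |
| beta | 4.00 | 26.2 | 69.0 |

(each reading ± 0.5 percentage points)

- the substrate standing at 5.0 h, as a percentage of the substrate charged
- the mono adduct standing at 5.0 h, as a percentage of the substrate charged
- the double product standing at 5.0 h, as a percentage of the substrate charged
- the tris adduct standing at 5.0 h, as a percentage of the substrate charged

- a reading or a percentage of mono adduct counts all its forms, free or not

I count everything in fractions of the substrate charge. Each substrate that reacts takes one reagent, so while nothing goes beyond mono adduct, the excess of reagent over substrate stays constant. I freeze that excess, and the substrate curve then has a closed form. The first alpha reading gives its rate constant per unit fraction, 0.431 h⁻¹, a reading with its scatter.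

The flask starts with an excess of 1.00. Held there, it leaves 6.14% substrate, my lower bound. For the upper bound I take the alpha shortfall at 4.00 h, 19.7%, as a ceiling, since alpha had more reagent than the flask. If each lost unit took two more reagent, the excess is 0.606. Frozen there from the start, it leaves 12.3%. I commit to the middle, 9.21%.

The forecast says 8.5% substrate, lower than my middle but inside the bracket. It adds 77% mono adduct, 12% double product and 2.5% tris adduct, noting that “The runs never separate double from tris”.

The flask gives 7.48% substrate, 78.6% mono adduct, 8.56% double product and 5.38% tris adduct, within the forecast's tolerance.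

    reagent + double product ⇌ tris adduct (K = 14.0 L mol⁻¹, k = 0.00830 L mol⁻¹ s⁻¹)
    substrate + reagent → mono adduct (k = 0.00230 L mol⁻¹ s⁻¹)
    crystals ⇌ mono adduct, rate k3*(cs3 - [mono adduct]) while solid is left; crystals form when [mono adduct] > cs3 (solubility = 2.20 mM, k = 0.00400 s⁻¹)
    reagent + mono adduct → double product (k = 0.00230 L mol⁻¹ s⁻¹)

In the flask, dissolved mono adduct has a half-life of 0.79 h by its conversion into double product alone, with the other concentrations as charged, which is shorter than 5.0 h, yet at 5.00 h 74.3% of the substrate charged stands as crystals, counted within the mono adduct. The excess in the flask at 5.0 h stands at 0.807, between my two frozen values. Now I freeze the reagent left at 5.0 h and treat the late loss of substrate as pseudo-first-order, at 0.380 h⁻¹. For the same flask left until 8.0 h, this takes 7.48% substrate down to 2.39%, and the computed result is 2.53%.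

The readings were generated by integration with constants of no real substance; noise was put on by code.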